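**Retrosynthetic overview**
- Target ← hydrogenolysis of its O-benzyl ether; the C3 methyl ← CH2OTs ← CH2OH ← the acyl carbon of an N-acyl oxazolidinone.
- The diarylmethine (C1) ← Friedel–Crafts arylation of a benzylic aldol carbinol with 1,2,4-trimethoxybenzene; C1 then carries two identical aryl groups and is no longer a stereocenter.
- The C1–C2 bond ← Evans boron glycolate syn-aldol between (S)-4-benzyl-3-(benzyloxyacetyl)oxazolidin-2-one and 2,4,5-trimethoxybenzaldehyde; this sets C2, the only stereocenter of the target.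
- No ring is formed: both trimethoxyphenyl rings are bought intact (one as the aldehyde, one as the arene).

Assumption: the target SMILES is read as the (2R)-alcohol. Atom labels C1 (diarylmethine), C2 (carbinol) and C3 (methyl) refer to the target.

**Step 1**
Reactants: 1 (4S)-4-benzyl-1,3-oxazolidin-2-one; 2 (benzyloxy)acetyl chloride
Product: 4 (4S)-4-benzyl-3-[(benzyloxy)acetyl]-1,3-oxazolidin-2-one, via N-lithio oxazolidinone 3 (not isolated)
Conditions: n-BuLi (1.05 equiv), THF, −78 °C, 30 min; then 2 (1.1 equiv), −78 → 0 °C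
Reagents that add atoms: none
Why: N-acylation of the lithiated oxazolidinone by the acid chloride (nucleophilic acyl substitution) is the standard high-yielding way to load an Evans auxiliary, and the auxiliary stereocenter is not touched.

**Step 2**
Reactants: 4 (4S)-4-benzyl-3-[(benzyloxy)acetyl]-1,3-oxazolidin-2-one; 5 2,4,5-trimethoxybenzaldehyde
Product: 8 (4S)-4-benzyl-3-[(2S,3R)-2-(benzyloxy)-3-hydroxy-3-(2,4,5-trimethoxyphenyl)propanoyl]-1,3-oxazolidin-2-one, via dibutylboron Z-enolate 6 (not isolated), via dibutylboron aldolate 7 (not isolated)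
Conditions: Bu2BOTf (1.2 equiv), Et3N (1.4 equiv), CH2Cl2, −78 → 0 °C, 1 h; 5 (1.2 equiv), −78 → 0 °C, 3 h; then pH 7 phosphate buffer, MeOH, 30% aq. H2O2, 0 °C, 1 h; chromatography on Et3N-washed silica
Reagents that add atoms: none
Why: Evans boron glycolate syn-aldol, in which soft enolisation gives the Z-enolate that adds through a closed Zimmerman–Traxler chair on the face opposite the C4 benzyl group of the auxiliary, setting the benzyloxy-bearing carbon as S (it becomes C2 of the target) and the carbinol carbon as R, with minor diastereomers removed by chromatography.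

**Step 3**
Reactants: 8 (4S)-4-benzyl-3-[(2S,3R)-2-(benzyloxy)-3-hydroxy-3-(2,4,5-trimethoxyphenyl)propanoyl]-1,3-oxazolidin-2-one; 9 1,2,4-trimethoxybenzene
Product: 10 (4S)-4-benzyl-3-[(2S)-2-(benzyloxy)-3,3-bis(2,4,5-trimethoxyphenyl)propanoyl]-1,3-oxazolidin-2-one
Conditions: 9 (3 equiv), Bi(OTf)3 (10 mol %), MeNO2, 0 °C → rt
Reagents that add atoms: none
Why: Friedel–Crafts arylation through an SN1 benzylic cation, which the ortho- and para-methoxy groups make easy to form and which 1,2,4-trimethoxybenzene traps at its most nucleophilic C5 position faster than the cation can lose the adjacent proton, so the new ring is again 2,4,5-trimethoxyphenyl, the former carbinol carbon stops being a stereocenter and the neighbouring S center is not involved.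

**Step 4**
Reactants: 10 (4S)-4-benzyl-3-[(2S)-2-(benzyloxy)-3,3-bis(2,4,5-trimethoxyphenyl)propanoyl]-1,3-oxazolidin-2-one
Product: 11 (2S)-2-(benzyloxy)-3,3-bis(2,4,5-trimethoxyphenyl)propan-1-ol
Conditions: LiBH4 (2 equiv), THF, 0 °C → rt; sat. aq. NH4Cl
Reagents that add atoms: none
Why: Reductive cleavage of the N-acyl oxazolidinone by borohydride (exocyclic acyl attack, imide to primary alcohol) releases the auxiliary for recovery without touching the stereocenter.

**Step 5**
Reactants: 11 (2S)-2-(benzyloxy)-3,3-bis(2,4,5-trimethoxyphenyl)propan-1-ol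
Product: 12 (2S)-2-(benzyloxy)-3,3-bis(2,4,5-trimethoxyphenyl)propyl 4-methylbenzenesulfonate
Conditions: TsCl (1.5 equiv), Et3N (2 equiv), DMAP (0.1 equiv), CH2Cl2, 0 °C → rt
Reagents that add atoms: p-toluenesulfonyl chloride, Cc1ccc(cc1)S(=O)(=O)Cl
Why: O-Sulfonylation of the only free hydroxyl, a primary alcohol, is routine and activates that carbon for deoxygenation.

**Step 6**
Reactants: 12 (2S)-2-(benzyloxy)-3,3-bis(2,4,5-trimethoxyphenyl)propyl 4-methylbenzenesulfonate
Product: 13 1,1'-[(2R)-2-(benzyloxy)propane-1,1-diyl]bis(2,4,5-trimethoxybenzene)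
Conditions: LiEt3BH (3 equiv, 1 M in THF), THF, 0 °C → rt (40 °C if slow); H2O quench
Reagents that add atoms: none
Why: SN2 hydride displacement of the primary tosylate by LiEt3BH (reductive deoxygenation) turns CH2OTs into the C3 methyl, with the stereocenter spatially unchanged and its descriptor switching from S to R only because CH3 now ranks below the diarylmethyl group.

**Step 7**
Reactants: 13 1,1'-[(2R)-2-(benzyloxy)propane-1,1-diyl]bis(2,4,5-trimethoxybenzene)
Product: 14 (2R)-1,1-bis(2,4,5-trimethoxyphenyl)propan-2-ol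
Conditions: H2 (1 atm), Pd(OH)2/C (20 wt %), EtOAc/EtOH 1:1, rt
Reagents that add atoms: none
Why: Catalytic hydrogenolysis cleaves only the O-benzyl C–O bond, leaving the aryl methyl ethers, the diarylmethine C–H and the configuration at C2 untouched, so the (R)-alcohol is released.

**Compound list**
1 | (4S)-4-benzyl-1,3-oxazolidin-2-one | O=C1N[C@@H](Cc2ccccc2)CO1 | starting material
2 | (benzyloxy)acetyl chloride | O=C(Cl)COCc1ccccc1 | starting material
3 | N-lithio (4S)-4-benzyl-1,3-oxazolidin-2-one | [Li]N1C(=O)OC[C@@H]1Cc1ccccc1 | intermediate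
4 | (4S)-4-benzyl-3-[(benzyloxy)acetyl]-1,3-oxazolidin-2-one | O=C(COCc1ccccc1)N1C(=O)OC[C@@H]1Cc1ccccc1 | intermediate
5 | 2,4,5-trimethoxybenzaldehyde | O=Cc1cc(OC)c(OC)cc1OC | starting material
6 | dibutylboron Z-enolate of 4 | CCCCB(CCCC)O/C(=C\OCc1ccccc1)N1C(=O)OC[C@@H]1Cc1ccccc1 | intermediate
7 | dibutylboron aldolate of 8 (O-dibutylboryl derivative at the carbinol oxygen) | O=C([C@@H](OCc1ccccc1)[C@H](OB(CCCC)CCCC)c1cc(OC)c(OC)cc1OC)N1C(=O)OC[C@@H]1Cc1ccccc1 | intermediate
8 | (4S)-4-benzyl-3-[(2S,3R)-2-(benzyloxy)-3-hydroxy-3-(2,4,5-trimethoxyphenyl)propanoyl]-1,3-oxazolidin-2-one | O=C([C@@H](OCc1ccccc1)[C@H](O)c1cc(OC)c(OC)cc1OC)N1C(=O)OC[C@@H]1Cc1ccccc1 | intermediate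
9 | 1,2,4-trimethoxybenzene | COc1ccc(OC)c(OC)c1 | starting material
10 | (4S)-4-benzyl-3-[(2S)-2-(benzyloxy)-3,3-bis(2,4,5-trimethoxyphenyl)propanoyl]-1,3-oxazolidin-2-one | O=C([C@@H](OCc1ccccc1)C(c1cc(OC)c(OC)cc1OC)c1cc(OC)c(OC)cc1OC)N1C(=O)OC[C@@H]1Cc1ccccc1 | intermediate
11 | (2S)-2-(benzyloxy)-3,3-bis(2,4,5-trimethoxyphenyl)propan-1-ol | OC[C@@H](OCc1ccccc1)C(c1cc(OC)c(OC)cc1OC)c1cc(OC)c(OC)cc1OC | intermediate
12 | (2S)-2-(benzyloxy)-3,3-bis(2,4,5-trimethoxyphenyl)propyl 4-methylbenzenesulfonate | Cc1ccc(cc1)S(=O)(=O)OC[C@@H](OCc1ccccc1)C(c1cc(OC)c(OC)cc1OC)c1cc(OC)c(OC)cc1OC | intermediate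
13 | 1,1'-[(2R)-2-(benzyloxy)propane-1,1-diyl]bis(2,4,5-trimethoxybenzene) | C[C@@H](OCc1ccccc1)C(c1cc(OC)c(OC)cc1OC)c1cc(OC)c(OC)cc1OC | intermediate
14 | (2R)-1,1-bis(2,4,5-trimethoxyphenyl)propan-2-ol | COc1cc(OC)c(C(c2cc(OC)c(OC)cc2OC)[C@@H](C)O)cc1OC | target

**Totals**
Total step count: 7. Longest linear sequence: 7 steps (1 → 4 → 8 → 10 → 11 → 12 → 13 → 14).

**Three steps most likely to fail, with fallbacks**

Step 3 (Friedel–Crafts arylation on the aldol imide). The risk is that the benzylic cation next to the imide loses the C2 proton (elimination or scrambling of C2) or that the aldol reverts, instead of being trapped by the arene. The fallback sets out from 8 and removes the carbonyl before the ionisation. Compound 8 is reduced with LiBH4 in THF at 0 °C, which releases the auxiliary and gives the diol (1R,2R)-2-(benzyloxy)-1-(2,4,5-trimethoxyphenyl)propane-1,3-diol F1. The arylation is then run on this carbonyl-free benzylic carbinol with 9 (3 equiv) and TFA in CH2Cl2 at −20 °C (or catalytic Bi(OTf)3), where the C2 proton is no longer acidified. This gives the primary alcohol directly, so the fallback comes back to the route at 11.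

Step 4 (LiBH4 cleavage of the hindered imide). The risk is endocyclic attack at the oxazolidinone carbonyl (ring-opened hydroxy amide) because the acyl carbon is flanked by the benzyloxy and diarylmethyl groups. The fallback sets out from 10 and changes to hydrolysis followed by acid reduction. LiOH/H2O2 in THF/H2O at 0 °C (hydroperoxide attacks the exocyclic carbonyl selectively) gives (2S)-2-(benzyloxy)-3,3-bis(2,4,5-trimethoxyphenyl)propanoic acid F2 and the recovered auxiliary. Reduction of the acid with BH3·SMe2 in THF at 0 °C → rt then comes back to the route at 11.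

Step 6 (hydride displacement of the tosylate). The risk is slow SN2 at a β-branched, β-alkoxy primary carbon, with competing S–O cleavage returning 11. The fallback sets out from 11 and replaces the ionic displacement with a radical reduction. I2, PPh3 and imidazole in toluene at rt give the iodide 1,1'-[(2S)-2-(benzyloxy)-3-iodopropane-1,1-diyl]bis(2,4,5-trimethoxybenzene) F3. Bu3SnH with catalytic AIBN in toluene at 80 °C then removes the iodine through the primary radical, which is insensitive to steric hindrance, and comes back to the route at 13.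

**Further compounds**
F1 | step 3 | (1R,2R)-2-(benzyloxy)-1-(2,4,5-trimethoxyphenyl)propane-1,3-diol | OC[C@@H](OCc1ccccc1)[C@H](O)c1cc(OC)c(OC)cc1OC
F2 | step 4 | (2S)-2-(benzyloxy)-3,3-bis(2,4,5-trimethoxyphenyl)propanoic acid | OC(=O)[C@@H](OCc1ccccc1)C(c1cc(OC)c(OC)cc1OC)c1cc(OC)c(OC)cc1OC
F3 | step 6 | 1,1'-[(2S)-2-(benzyloxy)-3-iodopropane-1,1-diyl]bis(2,4,5-trimethoxybenzene) | IC[C@@H](OCc1ccccc1)C(c1cc(OC)c(OC)cc1OC)c1cc(OC)c(OC)cc1OC
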